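**Assumption:** the only stereocentre is C2 of the flavan unit and is S (read from the SMILES); the C3–C6'' axis is not defined in the target and is left free. Compounds 3, 9 and 11 are bought.

**Retrosynthetic overview**
1. Target 17 ⇐ one hydrogenolysis of 16 that removes six O-benzyl groups and a C8 bromine blocking group.
2. 16 ⇐ C3(flavone)–C6(flavan) bond: the α-carbon of an apigenin-type 1,3-diketone is used as an enolonium equivalent (phenyliodonium ylide 13) and is attacked by C6–H of the (2S)-flavan 8.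
3. 8 ⇐ NBS at C8 of flavan 7 ⇐ Mitsunobu closure of (R)-carbinol 6 ⇐ tandem asymmetric transfer hydrogenation of retro-chalcone 4 ⇐ aldehyde 2 + ketone 3.
4. 13 ⇐ diketone 12 ⇐ Claisen condensation of MOM-protected acetophenone 10 with ester 11.
5. Ring order: the flavan pyran ring is closed first (step 4); the flavone pyranone ring is closed last, in the pot of the key coupling (step 9).

**Route**

Step 1
Reactants: 1 2,4,6-trihydroxybenzaldehyde
Product: 2 2,4-bis(benzyloxy)-6-hydroxybenzaldehyde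
Conditions: BnBr (2.05 equiv), K2CO3, DMF, 0 °C to rt
Reagents that add atoms: benzyl bromide, BrCc1ccccc1
Why: Williamson etherification alkylates the two non-chelated phenols, while the remaining ortho-OH, hydrogen-bonded to the aldehyde, stays free.

Step 2
Reactants: 2 2,4-bis(benzyloxy)-6-hydroxybenzaldehyde; 3 1-[4-(benzyloxy)phenyl]ethan-1-one
Product: 4 (2E)-3-[2,4-bis(benzyloxy)-6-hydroxyphenyl]-1-[4-(benzyloxy)phenyl]prop-2-en-1-one
Conditions: KOH (50% aq), EtOH/THF, rt, 36 h; then AcOH to pH 6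
Reagents that add atoms: none
Why: Claisen–Schmidt condensation of the acetophenone enolate with the non-enolisable aldehyde, followed by E1cB dehydration, gives the E-enone; the mild acidic quench avoids flavylium formation.

Step 3
Reactants: 4 (2E)-3-[2,4-bis(benzyloxy)-6-hydroxyphenyl]-1-[4-(benzyloxy)phenyl]prop-2-en-1-one
Product: 6 (1R)-3-[2,4-bis(benzyloxy)-6-hydroxyphenyl]-1-[4-(benzyloxy)phenyl]propan-1-ol, via saturated ketone 5 (not isolated)
Conditions: RuCl(p-cymene)[(R,R)-TsDPEN] (2 mol %), HCO2H/Et3N (5:2), DMF, 40 °C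
Reagents that add atoms: none
Why: Noyori-type asymmetric transfer hydrogenation run in tandem: hydride first adds in conjugate fashion to the chalcone, then the Ru–H/N–H catalyst reduces the aryl ketone, the (R,R)-ligand giving the (R)-carbinol as for simple aryl alkyl ketones.

Step 4
Reactants: 6 (1R)-3-[2,4-bis(benzyloxy)-6-hydroxyphenyl]-1-[4-(benzyloxy)phenyl]propan-1-ol
Product: 7 (2S)-5,7-bis(benzyloxy)-2-[4-(benzyloxy)phenyl]chromane
Conditions: PPh3, DIAD, toluene/THF, −20 to 0 °C
Reagents that add atoms: none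
Why: Intramolecular Mitsunobu etherification: the phenol displaces the activated benzylic oxygen with inversion, so the (R)-carbinol gives the (2S)-chromane; low temperature and a low-polarity solvent suppress ionisation.

Step 5
Reactants: 7 (2S)-5,7-bis(benzyloxy)-2-[4-(benzyloxy)phenyl]chromane
Product: 8 (2S)-5,7-bis(benzyloxy)-2-[4-(benzyloxy)phenyl]-8-bromochromane
Conditions: NBS (1.0 equiv), CH2Cl2, −78 to 0 °C
Reagents that add atoms: N-bromosuccinimide, O=C1CCC(=O)N1Br
Why: Electrophilic aromatic bromination goes to C8 (flanked by the ring oxygen and one OBn) and not to the more hindered C6, as with benzylated catechins, so bromine blocks C8 and leaves C6–H as the only free position of ring A.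

Step 6
Reactants: 9 1-[2,4-bis(benzyloxy)-6-hydroxyphenyl]ethan-1-one
Product: 10 1-[2,4-bis(benzyloxy)-6-(methoxymethoxy)phenyl]ethan-1-one
Conditions: NaH, MOMCl, DMF, 0 °C to rt
Reagents that add atoms: chloromethyl methyl ether, COCCl
Why: O-alkylation of the sodium phenoxide masks the ortho-oxygen so that it cannot intercept the enolonium later, and the acetal can be removed by acid when ring closure is wanted.

Step 7
Reactants: 10 1-[2,4-bis(benzyloxy)-6-(methoxymethoxy)phenyl]ethan-1-one; 11 methyl 4-(benzyloxy)benzoate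
Product: 12 1-[2,4-bis(benzyloxy)-6-(methoxymethoxy)phenyl]-3-[4-(benzyloxy)phenyl]propane-1,3-dione
Conditions: NaH (3 equiv), THF, 65 °C; then AcOH
Reagents that add atoms: none
Why: Crossed Claisen condensation: the ketone enolate is acylated by the non-enolisable ester and deprotonation of the β-diketone drives the equilibrium.

Step 8
Reactants: 12 1-[2,4-bis(benzyloxy)-6-(methoxymethoxy)phenyl]-3-[4-(benzyloxy)phenyl]propane-1,3-dione
Product: 13 1-[2,4-bis(benzyloxy)-6-(methoxymethoxy)phenyl]-3-[4-(benzyloxy)phenyl]-2-(phenyl-λ3-iodanylidene)propane-1,3-dione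
Conditions: PhI(OAc)2 (1.05 equiv), KOH, MeOH/CH2Cl2, 0 °C; used at once
Reagents that add atoms: (diacetoxyiodo)benzene, CC(=O)OI(OC(C)=O)c1ccccc1
Why: Condensation of the diketone enolate with PhI(OAc)2 gives the stabilised phenyliodonium ylide (iodonium ylide formation, known for dibenzoylmethane-type diketones), an isolable enolonium precursor that carries no free oxidant into the coupling.

Step 9
Reactants: 13 1-[2,4-bis(benzyloxy)-6-(methoxymethoxy)phenyl]-3-[4-(benzyloxy)phenyl]-2-(phenyl-λ3-iodanylidene)propane-1,3-dione (1.5 equiv); 8 (2S)-5,7-bis(benzyloxy)-2-[4-(benzyloxy)phenyl]-8-bromochromane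
Product: 16 5,7-bis(benzyloxy)-2-[4-(benzyloxy)phenyl]-3-{(2S)-5,7-bis(benzyloxy)-2-[4-(benzyloxy)phenyl]-8-bromochroman-6-yl}-4H-chromen-4-one, via aryl diketone 14 (not isolated), via hydroxy diketone 15 (not isolated)
Conditions: BF3·OEt2 (20 mol %), CH2Cl2, −40 to 0 °C; then HCl, MeOH, 45 °C
Reagents that add atoms: none
Why: Proposed new method: acid-catalysed C-arylation of a β-diketone phenyliodonium ylide — complexation/protonation of 13 gives an α-(phenyl-λ3-iodanyl) diketone, an enolonium equivalent whose normally nucleophilic α-carbon is attacked by the only free ring-A position of 8 (C6, activated by three oxygens) with loss of PhI, the proton freed on rearomatisation regenerating the acid; HCl/MeOH then removes the MOM group and the freed phenol closes onto the 4-(benzyloxy)benzoyl carbonyl and dehydrates to the chromone (cyclodehydration), while the benzylated oxygens of the flavan unit cannot form a benzofuran and the flavan C2 centre is not touched; closest known reaction type: C–C bond formation of trivalent-iodine enolonium species (from silyl enol ethers and PhI(OH)OTs/BF3·OEt2) with allylsilanes, enol ethers and indoles, and the acid-promoted α-functionalisation of β-dicarbonyl iodonium ylides by HX.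

Step 10
Reactants: 16 5,7-bis(benzyloxy)-2-[4-(benzyloxy)phenyl]-3-{(2S)-5,7-bis(benzyloxy)-2-[4-(benzyloxy)phenyl]-8-bromochroman-6-yl}-4H-chromen-4-one
Product: 17 5,7-dihydroxy-2-(4-hydroxyphenyl)-3-[(2S)-5,7-dihydroxy-2-(4-hydroxyphenyl)chroman-6-yl]-4H-chromen-4-one
Conditions: H2 (1 atm), Pd/C (10 wt %), NaOAc, THF/MeOH, rt
Reagents that add atoms: none
Why: Heterogeneous hydrogenolysis cleaves all six O-benzyl groups and the C8–Br bond (hydrodehalogenation, HBr buffered by acetate), while the tetrasubstituted chromone C2=C3 bond and the chroman C2–O bond survive at 1 atm and room temperature, so the stereocentre is kept.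

**Compound list**
1 | 2,4,6-trihydroxybenzaldehyde | O=Cc1c(O)cc(O)cc1O | starting material
2 | 2,4-bis(benzyloxy)-6-hydroxybenzaldehyde | O=Cc1c(O)cc(OCc2ccccc2)cc1OCc1ccccc1 | intermediate
3 | 1-[4-(benzyloxy)phenyl]ethan-1-one | CC(=O)c1ccc(OCc2ccccc2)cc1 | starting material
4 | (2E)-3-[2,4-bis(benzyloxy)-6-hydroxyphenyl]-1-[4-(benzyloxy)phenyl]prop-2-en-1-one | O=C(/C=C/c1c(O)cc(OCc2ccccc2)cc1OCc1ccccc1)c1ccc(OCc2ccccc2)cc1 | intermediate
5 | 3-[2,4-bis(benzyloxy)-6-hydroxyphenyl]-1-[4-(benzyloxy)phenyl]propan-1-one | O=C(CCc1c(O)cc(OCc2ccccc2)cc1OCc1ccccc1)c1ccc(OCc2ccccc2)cc1 | intermediate (not isolated)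
6 | (1R)-3-[2,4-bis(benzyloxy)-6-hydroxyphenyl]-1-[4-(benzyloxy)phenyl]propan-1-ol | O[C@@H](c1ccc(OCc2ccccc2)cc1)CCc1c(O)cc(OCc2ccccc2)cc1OCc1ccccc1 | intermediate
7 | (2S)-5,7-bis(benzyloxy)-2-[4-(benzyloxy)phenyl]chromane | C(c1ccccc1)Oc1cc2c(c(OCc3ccccc3)c1)CC[C@@H](c1ccc(OCc3ccccc3)cc1)O2 | intermediate
8 | (2S)-5,7-bis(benzyloxy)-2-[4-(benzyloxy)phenyl]-8-bromochromane | C(c1ccccc1)Oc1c(Br)c2c(c(OCc3ccccc3)c1)CC[C@@H](c1ccc(OCc3ccccc3)cc1)O2 | intermediate
9 | 1-[2,4-bis(benzyloxy)-6-hydroxyphenyl]ethan-1-one | CC(=O)c1c(O)cc(OCc2ccccc2)cc1OCc1ccccc1 | starting material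
10 | 1-[2,4-bis(benzyloxy)-6-(methoxymethoxy)phenyl]ethan-1-one | CC(=O)c1c(OCOC)cc(OCc2ccccc2)cc1OCc1ccccc1 | intermediate
11 | methyl 4-(benzyloxy)benzoate | COC(=O)c1ccc(OCc2ccccc2)cc1 | starting material
12 | 1-[2,4-bis(benzyloxy)-6-(methoxymethoxy)phenyl]-3-[4-(benzyloxy)phenyl]propane-1,3-dione | O=C(CC(=O)c1ccc(OCc2ccccc2)cc1)c1c(OCOC)cc(OCc2ccccc2)cc1OCc1ccccc1 | intermediate
13 | 1-[2,4-bis(benzyloxy)-6-(methoxymethoxy)phenyl]-3-[4-(benzyloxy)phenyl]-2-(phenyl-λ3-iodanylidene)propane-1,3-dione (iodonium ylide) | O=C(c1c(OCOC)cc(OCc2ccccc2)cc1OCc1ccccc1)[C-]([I+]c1ccccc1)C(=O)c1ccc(OCc2ccccc2)cc1 | intermediate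
14 | 1-[2,4-bis(benzyloxy)-6-(methoxymethoxy)phenyl]-3-[4-(benzyloxy)phenyl]-2-{(2S)-5,7-bis(benzyloxy)-2-[4-(benzyloxy)phenyl]-8-bromochroman-6-yl}propane-1,3-dione (epimers at the diketone carbon, enolisable) | O=C(c1c(OCOC)cc(OCc2ccccc2)cc1OCc1ccccc1)C(C(=O)c1ccc(OCc2ccccc2)cc1)c1c(OCc2ccccc2)c(Br)c2c(c1OCc1ccccc1)CC[C@@H](c1ccc(OCc3ccccc3)cc1)O2 | intermediate (not isolated)
15 | 1-[2,4-bis(benzyloxy)-6-hydroxyphenyl]-3-[4-(benzyloxy)phenyl]-2-{(2S)-5,7-bis(benzyloxy)-2-[4-(benzyloxy)phenyl]-8-bromochroman-6-yl}propane-1,3-dione (epimers at the diketone carbon, enolisable) | O=C(c1c(O)cc(OCc2ccccc2)cc1OCc1ccccc1)C(C(=O)c1ccc(OCc2ccccc2)cc1)c1c(OCc2ccccc2)c(Br)c2c(c1OCc1ccccc1)CC[C@@H](c1ccc(OCc3ccccc3)cc1)O2 | intermediate (not isolated)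
16 | 5,7-bis(benzyloxy)-2-[4-(benzyloxy)phenyl]-3-{(2S)-5,7-bis(benzyloxy)-2-[4-(benzyloxy)phenyl]-8-bromochroman-6-yl}-4H-chromen-4-one | O=c1c(-c2c(OCc3ccccc3)c(Br)c3c(c2OCc2ccccc2)CC[C@@H](c2ccc(OCc4ccccc4)cc2)O3)c(-c2ccc(OCc3ccccc3)cc2)oc2cc(OCc3ccccc3)cc(OCc3ccccc3)c12 | intermediate
17 | 5,7-dihydroxy-2-(4-hydroxyphenyl)-3-[(2S)-5,7-dihydroxy-2-(4-hydroxyphenyl)chroman-6-yl]-4H-chromen-4-one (CNP0304187.1) | O=c1c(-c2c(O)cc3c(c2O)CC[C@@H](c2ccc(O)cc2)O3)c(-c2ccc(O)cc2)oc2cc(O)cc(O)c12 | target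

**Step count**
Total: 10 steps. Longest linear sequence: 7 steps (1, 2, 3, 4, 5, 9, 10); the diketone branch (6, 7, 8) joins at step 9.

**Steps most likely to fail, with fallbacks**

Step 9 (key coupling). C6 of 8 is flanked by two benzyloxy groups and the electrophilic carbon is secondary and carries two aroyl groups, so the attack may be too slow. Competing paths are loss of the MOM group before coupling, capture of the enolonium by a ring-A oxygen of 13 to give a coumaranone, and ipso attack at C8–Br. The fallback keeps the same polarity reversal but uses a primary enolonium and builds the flavone afterwards. It sets out from ketone 10 and bromide 8. Ketone 10 is silylated (TMSOTf, Et3N, CH2Cl2, 0 °C) to the trimethylsilyl enol ether {1-[2,4-bis(benzyloxy)-6-(methoxymethoxy)phenyl]ethenyl}oxy(trimethyl)silane F1. Treatment of this with PhI(OH)OTs and BF3·OEt2 at −78 °C gives the trivalent-iodine enolonium species, which is intercepted by 8 to give the deoxybenzoin 1-[2,4-bis(benzyloxy)-6-(methoxymethoxy)phenyl]-2-{(2S)-5,7-bis(benzyloxy)-2-[4-(benzyloxy)phenyl]-8-bromochroman-6-yl}ethan-1-one F2. HCl/MeOH removes the MOM group to give the hydroxy deoxybenzoin 1-[2,4-bis(benzyloxy)-6-hydroxyphenyl]-2-{(2S)-5,7-bis(benzyloxy)-2-[4-(benzyloxy)phenyl]-8-bromochroman-6-yl}ethan-1-one F3. O-Aroylation with 4-(benzyloxy)benzoyl chloride (O=C(Cl)c1ccc(OCc2ccccc2)cc1) in pyridine gives the aryl ester 3,5-bis(benzyloxy)-2-({(2S)-5,7-bis(benzyloxy)-2-[4-(benzyloxy)phenyl]-8-bromochroman-6-yl}acetyl)phenyl 4-(benzyloxy)benzoate F4. Baker–Venkataraman rearrangement of the ester (KOH, pyridine, 50 °C) comes back to the route at hydroxy diketone 15, which is cyclodehydrated with acid to 16 as in step 9.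

Step 4 (Mitsunobu closure). The carbinol is a 4-alkoxybenzylic alcohol, so the oxyphosphonium intermediate may ionise and erode the enantiomeric purity. The fallback sets the stereocentre by hydrogenation and involves no substitution at the benzylic carbon. It sets out from ketone 5, isolated by stopping after the conjugate reduction as described in the fallback for step 3. Acid-catalysed cyclodehydration (TsOH·H2O, toluene, reflux, water removal) gives the 4H-chromene 5,7-bis(benzyloxy)-2-[4-(benzyloxy)phenyl]-4H-chromene F5. Asymmetric hydrogenation of the enol-ether double bond with [Ir(cod)(tBu-PHOX)][B(C6H3(CF3)2)4] (ligand enantiomer chosen in a test run to give the 2S product; H2 50 bar, CH2Cl2, rt) comes back to the route at flavan 7.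

Step 3 (tandem transfer hydrogenation). The β-aryl group is very electron-rich, so conjugate hydride addition may be slow; 1,2-reduction would give an allylic alcohol that cyclises to a 2H-chromene. The fallback separates the two reductions and changes the asymmetric method (no new compound: F0). It sets out from chalcone 4. The C=C bond is hydrogenated with RhCl(PPh3)3 and H2 (1 atm, benzene/EtOH), which leaves the benzyl ethers and the ketone intact, and ketone 5 is isolated. Reduction with BH3·SMe2 (excess, to allow for the free phenol) and (S)-2-methyl-CBS-oxazaborolidine [(S)-1-methyl-3,3-diphenyltetrahydro-1H,3H-pyrrolo[1,2-c][1,3,2]oxazaborole] in THF at −20 °C gives the (R)-carbinol and comes back to the route at 6.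

**Further compounds**
F1 | step 9 | {1-[2,4-bis(benzyloxy)-6-(methoxymethoxy)phenyl]ethenyl}oxy(trimethyl)silane | C=C(O[Si](C)(C)C)c1c(OCOC)cc(OCc2ccccc2)cc1OCc1ccccc1
F2 | step 9 | 1-[2,4-bis(benzyloxy)-6-(methoxymethoxy)phenyl]-2-{(2S)-5,7-bis(benzyloxy)-2-[4-(benzyloxy)phenyl]-8-bromochroman-6-yl}ethan-1-one | O=C(Cc1c(OCc2ccccc2)c(Br)c2c(c1OCc1ccccc1)CC[C@@H](c1ccc(OCc3ccccc3)cc1)O2)c1c(OCOC)cc(OCc2ccccc2)cc1OCc1ccccc1
F3 | step 9 | 1-[2,4-bis(benzyloxy)-6-hydroxyphenyl]-2-{(2S)-5,7-bis(benzyloxy)-2-[4-(benzyloxy)phenyl]-8-bromochroman-6-yl}ethan-1-one | O=C(Cc1c(OCc2ccccc2)c(Br)c2c(c1OCc1ccccc1)CC[C@@H](c1ccc(OCc3ccccc3)cc1)O2)c1c(O)cc(OCc2ccccc2)cc1OCc1ccccc1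
F4 | step 9 | 3,5-bis(benzyloxy)-2-({(2S)-5,7-bis(benzyloxy)-2-[4-(benzyloxy)phenyl]-8-bromochroman-6-yl}acetyl)phenyl 4-(benzyloxy)benzoate | O=C(Cc1c(OCc2ccccc2)c(Br)c2c(c1OCc1ccccc1)CC[C@@H](c1ccc(OCc3ccccc3)cc1)O2)c1c(OC(=O)c2ccc(OCc3ccccc3)cc2)cc(OCc2ccccc2)cc1OCc1ccccc1
F5 | step 4 | 5,7-bis(benzyloxy)-2-[4-(benzyloxy)phenyl]-4H-chromene | C(c1ccccc1)Oc1cc2c(c(OCc3ccccc3)c1)CC=C(c1ccc(OCc3ccccc3)cc1)O2
F0 | step 3 | none | none
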